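## Retrosynthetic overview

- Target ⇒ Schenck ene reaction (C14–O, C13=C16) of the Δ13(14)-alkene 30 ⇒ B-alkyl Suzuki–Miyaura coupling (C12–C13) of the 9-vinyl decalin 22 with the butenolide vinyl iodide 28 (butenolide by ring-closing metathesis).
- 22 ⇒ ring B is adjusted after the cycloaddition: C7=C8 enone → 7α,8α-epoxide → dissolving-metal reduction (8α-OH, then 6α-OH); the C18 methyl ester is unmasked from an orthoester.
- Rings A and B ⇒ one intramolecular Diels–Alder reaction of the acyclic trienal 14: diene C5=C6(OSi)–C7=C8, dienophile C9=C10 (enal, C11=O), tether C1–C4; it forms C5–C10 and C8–C9.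
- Enabling feature: ring B carries oxygen on C6 and C8 (1,3) and the carbon C11 on C9, so it is the retron of a 2-silyloxydiene + enal adduct. Ring A (C1–C4) is a four-atom tether whose quaternary C4 (tert-alkyl-sized orthoester against methyl) fixes the diene face.
- 14 ⇐ (R)-2-allyl-2,6-dimethylcyclohexanone (palladium-catalysed decarboxylative allylation) by ozonolytic C–C cleavage of the ring. Ring order: rings A and B together (step 13), butenolide separately (step 23).

Key step: step 13

## Remarks and assumptions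

- Numbering of the target is used for all intermediates: decalin C1–C10 (ring A C1–C5 and C10, ring B C5–C10); C17 on C8; C18 = 4α carboxyl carbon; C19 = 4β methyl; C20 = 10β methyl; side chain C11–C15 with C16 on C13; butenolide O1', C2'–C5'. α is the face opposite the C10 methyl.
- OBO = 4-methyl-2,6,7-trioxabicyclo[2.2.2]octan-1-yl, the orthoester form of the C18 carboxyl group.
- It is assumed that (R)-t-BuPHOX delivers the (R)-ketone 3 and (S)-TRIP the (S)-carbinol 24; if the sense is opposite, the antipodal ligand or catalyst is used.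
- The allylation is expected to give high but not complete ee; acid 5 can be enriched by crystallising its salt with a chiral amine, and any residual minor enantiomer becomes a separable diastereomer after coupling with 28.

## Route

Step 1
Reactants: 1 2,6-dimethylcyclohexanone
Product: 2 allyl 2,6-dimethylcyclohex-1-en-1-yl carbonate
Conditions: LiN(SiMe3)2, TMEDA, THF, −78 °C; allyl chloroformate, −78 °C → rt
Reagents that add atoms: allyl chloroformate, C=CCOC(=O)Cl
Why: The only possible (tetrasubstituted) lithium enolate is O-acylated by the chloroformate in the presence of TMEDA (enol carbonate formation); no stereocenter of the target is set.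

Step 2
Reactants: 2 allyl 2,6-dimethylcyclohex-1-en-1-yl carbonate
Product: 3 (2R)-2-allyl-2,6-dimethylcyclohexanone (both C6 epimers)
Conditions: Pd2(dba)3 (2.5 mol %), (R)-t-BuPHOX (6 mol %), THF, 25 °C
Reagents that add atoms: none
Why: Decarboxylative asymmetric allylic alkylation (Tsuji–Trost type): zerovalent palladium ionises the allyl carbonate, CO2 is lost and the enolate–allyl pair recombines in the chiral ligand sphere, which sets the quaternary centre (future C4) as R.

Step 3
Reactants: 3 (2R)-2-allyl-2,6-dimethylcyclohexanone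
Product: 4 (6R)-6-allyl-2,6-dimethyl-1-(trimethylsilyloxy)cyclohex-1-ene
Conditions: LiN(iPr)2, THF, −78 → 0 °C; Me3SiCl, Et3N, −78 °C → rt
Reagents that add atoms: chlorotrimethylsilane, C[Si](C)(C)Cl
Why: Only C6 carries an α-hydrogen, so silyl enol ether formation is regiodefined and removes the uncontrolled C6 centre.

Step 4
Reactants: 4 (6R)-6-allyl-2,6-dimethyl-1-(trimethylsilyloxy)cyclohex-1-ene
Product: 5 (2R)-2-allyl-2-methyl-6-oxoheptanoic acid
Conditions: O3 (1.0 equiv, Sudan Red 7B end point), CH2Cl2, −78 °C; Me2S, −78 °C → rt; aqueous work-up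
Reagents that add atoms: ozone, [O-][O+]=O
Why: Ozonolysis cleaves the electron-rich tetrasubstituted silyl enol ether much faster than the monosubstituted allyl group, so the ring C–C bond is cut to the keto acid while the quaternary centre is untouched.

Step 5
Reactants: 5 (2R)-2-allyl-2-methyl-6-oxoheptanoic acid
Product: 6 (3-methyloxetan-3-yl)methyl (2R)-2-allyl-2-methyl-6-oxoheptanoate
Conditions: (3-methyloxetan-3-yl)methanol, DCC, DMAP (cat.), CH2Cl2, 0 °C → rt
Reagents that add atoms: (3-methyloxetan-3-yl)methanol, CC1(CO)COC1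
Why: Steglich esterification of the hindered acid with a primary alcohol; no stereocenter is affected.

Step 6
Reactants: 6 (3-methyloxetan-3-yl)methyl (2R)-2-allyl-2-methyl-6-oxoheptanoate
Product: 7 (6R)-6-methyl-6-(OBO)non-8-en-2-one
Conditions: BF3·OEt2 (0.25 equiv), CH2Cl2, −15 °C → rt; Et3N quench
Reagents that add atoms: none
Why: Lewis-acid-catalysed rearrangement of the oxetanylmethyl ester to the bicyclic orthoester, which turns the planar carboxyl group into a tert-alkyl-sized, base- and hydride-stable group.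

Step 7
Reactants: 7 (6R)-6-methyl-6-(OBO)non-8-en-2-one
Product: 8 ethyl (2E,7R)-3,7-dimethyl-7-(OBO)deca-2,9-dienoate
Conditions: (EtO)2P(O)CH2CO2Et, NaH, THF, 0 → 60 °C; minor Z isomer removed by chromatography
Reagents that add atoms: triethyl phosphonoacetate, CCOC(=O)CP(=O)(OCC)OCC
Why: Horner–Wadsworth–Emmons olefination of the unhindered methyl ketone is expected to favour the (E)-enoate (future C9=C10 with C1 trans to C11), and the isomers are separable.

Step 8
Reactants: 8 ethyl (2E,7R)-3,7-dimethyl-7-(OBO)deca-2,9-dienoate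
Product: 9 ethyl (2E,7R)-3,7-dimethyl-7-(OBO)-9-oxonon-2-enoate
Conditions: O3, CH2Cl2, pyridine, −78 °C (Sudan Red 7B end point); PPh3
Reagents that add atoms: ozone, [O-][O+]=O
Why: Chemoselective ozonolysis of the terminal alkene in the presence of the electron-poor trisubstituted enoate gives the aldehyde (future C6).

Step 9
Reactants: 9 ethyl (2E,7R)-3,7-dimethyl-7-(OBO)-9-oxonon-2-enoate
Product: 10 ethyl (2E,7R,10E)-9-hydroxy-3,7-dimethyl-7-(OBO)dodeca-2,10-dienoate (both C9 epimers)
Conditions: (E)-1-iodoprop-1-ene, CrCl2 (4 equiv), NiCl2 (1 mol %), DMF, rt; pH 7 work-up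
Reagents that add atoms: (E)-1-iodoprop-1-ene, C/C=C/I
Why: Nozaki–Hiyama–Kishi addition of the alkenylchromium reagent is selective for the aldehyde over ester and orthoester and keeps the E geometry; the new carbinol centre is oxidised in the next step.

Step 10
Reactants: 10 ethyl (2E,7R,10E)-9-hydroxy-3,7-dimethyl-7-(OBO)dodeca-2,10-dienoate
Product: 11 ethyl (2E,7R,10E)-3,7-dimethyl-7-(OBO)-9-oxododeca-2,10-dienoate
Conditions: activated MnO2, CH2Cl2, rt
Reagents that add atoms: none
Why: Neutral allylic oxidation with MnO2 gives the (E)-propenyl ketone without exposing the orthoester to acid.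

Step 11
Reactants: 11 ethyl (2E,7R,10E)-3,7-dimethyl-7-(OBO)-9-oxododeca-2,10-dienoate
Product: 12 ethyl (2E,7R,8Z,10E)-9-(tert-butyldimethylsilyloxy)-3,7-dimethyl-7-(OBO)dodeca-2,8,10-trienoate
Conditions: LiN(iPr)2 (1.05 equiv), THF, −78 °C; t-BuMe2SiCl, HMPA, −78 → 0 °C
Reagents that add atoms: tert-butyldimethylsilyl chloride, CC(C)(C)[Si](C)(C)Cl
Why: Kinetic α'-deprotonation of the enone at C5 (more acidic than the enoate γ-positions) and O-silylation give the cross-conjugated 2-silyloxydiene; the bulky C4 substituent is expected to force the (Z)-enolate with C4 cis to oxygen.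

Step 12
Reactants: 12 ethyl (2E,7R,8Z,10E)-9-(tert-butyldimethylsilyloxy)-3,7-dimethyl-7-(OBO)dodeca-2,8,10-trienoate
Product: 13 (2E,7R,8Z,10E)-9-(tert-butyldimethylsilyloxy)-3,7-dimethyl-7-(OBO)dodeca-2,8,10-trien-1-ol
Conditions: iBu2AlH (2.2 equiv), CH2Cl2, −78 °C; aq. potassium sodium tartrate
Reagents that add atoms: none
Why: 1,2-Reduction of the enoate to the allylic alcohol leaves the silyl dienol ether and the orthoester intact.

Step 13
Reactants: 13 (2E,7R,8Z,10E)-9-(tert-butyldimethylsilyloxy)-3,7-dimethyl-7-(OBO)dodeca-2,8,10-trien-1-ol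
Product: 15 trans-fused Δ6-octalin aldehyde (9β-formyl; 6-silyl enol ether; 4α-OBO), via trienal 14 (not isolated)
Conditions: activated MnO2 (excess), CH2Cl2, rt; filtration through Celite; then toluene, BHT (cat.), 80 °C
Reagents that add atoms: none
Why: MnO2 oxidises the allylic alcohol to the (E)-enal 14, whose C9=C10 bond then undergoes a thermal, asynchronous normal-demand intramolecular Diels–Alder reaction with the 2-silyloxydiene C5=C6(OSi)–C7=C8, the nucleophilic terminus C5 bonding to the enal β-carbon C10 and C8 closing onto C9. The closest known reaction type is the oxidation-triggered type 1 intramolecular Diels–Alder reaction of 1,7,9-decatrienals and of 2-silyloxydienes with terminally activated (E)-dienophiles, which gives trans-fused octalins. Ring A is closed through the four-atom tether C1–C4 (fused mode, C5–C10 bond) and ring B is the cycloadduct ring itself (C5–C10 and C8–C9 bonds, new C6=C7 enol ether). C9 and C10 follow from the (E)-enal geometry (formyl cis to the C10 methyl), the trans fusion C5/C10 from the endo position of the formyl group, the 8β-methyl from the (E)-propenyl terminus, and all of them relative to C4 from the chair-like tether in which the orthoester cage lies equatorial (anti to the forming C5–C10 bond) and the small C4 methyl axial. The step needs endo over exo selectivity and a single diene face: the first rests on the carbonyl-endo preference of the enal, the second on the orthoester at C4, which cannot become syn-axial to the incoming C10 methyl.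

Step 14
Reactants: 15 trans-fused Δ6-octalin aldehyde
Product: 16 9β-vinyl Δ6-octalin silyl enol ether
Conditions: Ph3PCH3Br, KN(SiMe3)2, THF, 0 °C → rt
Reagents that add atoms: methyltriphenylphosphonium bromide, C[P+](c1ccccc1)(c1ccccc1)c1ccccc1.[Br-]
Why: Wittig methylenation of the equatorial aldehyde gives C11=C12; the equatorial 9β configuration is the thermodynamic one and is not at risk.

Step 15
Reactants: 16 9β-vinyl Δ6-octalin silyl enol ether
Product: 17 9β-vinyl Δ7-en-6-one
Conditions: Pd(OAc)2 (10 mol %), O2 (1 atm), DMSO, 40 °C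
Reagents that add atoms: none
Why: Saegusa–Ito oxidation: the palladium enolate formed on the open α face undergoes syn β-hydride elimination with the 8α-hydrogen to give the C7=C8 enone and erase the C8 centre.

Step 16
Reactants: 17 9β-vinyl Δ7-en-6-one
Product: 18 7α,8α-epoxy-6-ketone
Conditions: H2O2 (30 % aq.), NaOH, MeOH, 0 °C → rt
Reagents that add atoms: hydrogen peroxide, OO
Why: Weitz–Scheffer nucleophilic epoxidation; hydroperoxide should attack C8 from the α face, away from the axial C10 and C4β methyl groups, which places the oxygen on C8 α and the methyl β.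

Step 17
Reactants: 18 7α,8α-epoxy-6-ketone
Product: 20 6α,8α-diol orthoester (9β-vinyl), via hydroxy ketone 19 (not isolated)
Conditions: Li (excess), NH3 (l), THF, t-BuOH (2 equiv), −78 → −33 °C; NH4Cl
Reagents that add atoms: none
Why: Dissolving-metal reduction first cleaves the C7–O bond of the α,β-epoxy ketone with retention at C8 (8α-OH), then reduces the hindered C6 ketone under thermodynamic control to the equatorial 6α-alcohol; the orthoester and the isolated vinyl group are inert.

Step 18
Reactants: 20 6α,8α-diol orthoester (9β-vinyl)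
Product: 22 methyl ester diol (9β-vinyl), via diol ester 21 (not isolated)
Conditions: PPTS (cat.), MeOH/H2O (10:1), rt; then NaOMe (excess), MeOH, 50 °C
Reagents that add atoms: water, O; methanol, CO
Why: Mild acid hydrolysis opens the orthoester to the 2,2-bis(hydroxymethyl)propyl ester, and base-mediated transesterification (which may be assisted by the neighbouring 6α-hydroxyl) gives the methyl ester without touching any stereocenter.

Step 19
Reactants: 23 methacrolein
Product: 24 (3S)-2-methylhex-1-en-5-yn-3-ol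
Conditions: allenylboronic acid pinacol ester, (S)-TRIP phosphoric acid (5 mol %), 4 Å MS, toluene, −20 °C
Reagents that add atoms: allenylboronic acid pinacol ester, C=C=CB1OC(C)(C)C(C)(C)O1
Why: Chiral-phosphoric-acid-catalysed asymmetric propargylation of the aldehyde through a closed six-membered transition state sets the carbinol centre (future C5') as S.

Step 20
Reactants: 24 (3S)-2-methylhex-1-en-5-yn-3-ol
Product: 25 (3S)-2-methylhept-1-en-5-yn-3-ol
Conditions: n-BuLi (2.1 equiv), THF, −78 °C; MeI (1.05 equiv), DMPU, −78 → 0 °C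
Reagents that add atoms: iodomethane, CI
Why: The alkoxide–acetylide dianion is alkylated at carbon (acetylide alkylation), which installs the future C16 methyl.

Step 21
Reactants: 25 (3S)-2-methylhept-1-en-5-yn-3-ol
Product: 26 (3S,5E)-6-iodo-2-methylhepta-1,5-dien-3-ol
Conditions: Cp2Zr(H)Cl (2.5 equiv), THF, rt → 40 °C; I2, 0 °C
Reagents that add atoms: iodine, II
Why: Hydrozirconation–iodination: syn addition with zirconium at the less hindered, methyl-bearing alkyne carbon (after equilibration with excess reagent) and iodinolysis with retention give the (E)-vinyl iodide.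

Step 22
Reactants: 26 (3S,5E)-6-iodo-2-methylhepta-1,5-dien-3-ol
Product: 27 (3S,5E)-6-iodo-2-methylhepta-1,5-dien-3-yl acrylate
Conditions: acryloyl chloride, Et3N, DMAP (cat.), CH2Cl2, 0 °C
Reagents that add atoms: acryloyl chloride, C=CC(=O)Cl
Why: O-Acylation of the secondary allylic alcohol; the stereocenter is not involved.

Step 23
Reactants: 27 (3S,5E)-6-iodo-2-methylhepta-1,5-dien-3-yl acrylate
Product: 28 (5S)-5-[(2E)-3-iodobut-2-en-1-yl]-4-methylfuran-2(5H)-one
Conditions: second-generation Grubbs catalyst (5 mol %), toluene, 80 °C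
Reagents that add atoms: none
Why: Ring-closing metathesis between the acrylate and the 1,1-disubstituted alkene forms the 4-methylbutenolide; the trisubstituted vinyl iodide does not take part.

Step 24
Reactants: 22 methyl ester diol (9β-vinyl); 28 (5S)-5-[(2E)-3-iodobut-2-en-1-yl]-4-methylfuran-2(5H)-one
Product: 30 Δ13(14)-(E)-alkene (deoxy precursor of the target), via alkylborane 29 (not isolated)
Conditions: 9-BBN (excess), THF, rt → 50 °C; then 28, Pd(dppf)Cl2 (10 mol %), Ph3As, K3PO4 (aq.), DMF, rt
Reagents that add atoms: none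
Why: Anti-Markovnikov hydroboration of the terminal vinyl group and B-alkyl Suzuki–Miyaura coupling with the vinyl iodide form C12–C13 with retention of the E geometry under mild base.

Step 25
Reactants: 30 Δ13(14)-(E)-alkene
Product: 31 target CNP0324515.1
Conditions: O2, tetraphenylporphyrin (cat.), visible light, CH2Cl2, −20 °C; HPLC separation
Reagents that add atoms: oxygen, O=O
Why: Schenck ene reaction: singlet oxygen abstracts hydrogen from the more crowded side of the (E)-trisubstituted alkene (cis effect), where the C16 methyl is expected to be favoured over the branched C15 methylene, giving C13=C16 and the C14 hydroperoxide; no facial control at C14 is expected from the substrate, so the (14S)-epimer is separated from its epimer and from the C13 regioisomer.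

## Compound list

1 | 2,6-dimethylcyclohexanone (cis/trans mixture) | CC1CCCC(C)C1=O | starting material
2 | allyl 2,6-dimethylcyclohex-1-en-1-yl carbonate | C=CCOC(=O)OC1=C(C)CCCC1C | intermediate
3 | (2R)-2-allyl-2,6-dimethylcyclohexanone (both C6 epimers) | C=CC[C@@]1(C)CCCC(C)C1=O | intermediate
4 | (6R)-6-allyl-2,6-dimethyl-1-(trimethylsilyloxy)cyclohex-1-ene | C=CC[C@@]1(C)CCCC(C)=C1O[Si](C)(C)C | intermediate
5 | (2R)-2-allyl-2-methyl-6-oxoheptanoic acid | C=CC[C@@](C)(CCCC(C)=O)C(=O)O | intermediate
6 | (3-methyloxetan-3-yl)methyl (2R)-2-allyl-2-methyl-6-oxoheptanoate | C=CC[C@@](C)(CCCC(C)=O)C(=O)OCC1(C)COC1 | intermediate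
7 | (6R)-6-methyl-6-(4-methyl-2,6,7-trioxabicyclo[2.2.2]octan-1-yl)non-8-en-2-one | C=CC[C@@](C)(CCCC(C)=O)C12OCC(C)(CO1)CO2 | intermediate
8 | ethyl (2E,7R)-3,7-dimethyl-7-(OBO)deca-2,9-dienoate | CCOC(=O)/C=C(\C)CCC[C@](C)(CC=C)C12OCC(C)(CO1)CO2 | intermediate
9 | ethyl (2E,7R)-3,7-dimethyl-7-(OBO)-9-oxonon-2-enoate | CCOC(=O)/C=C(\C)CCC[C@](C)(CC=O)C12OCC(C)(CO1)CO2 | intermediate
10 | ethyl (2E,7R,10E)-9-hydroxy-3,7-dimethyl-7-(OBO)dodeca-2,10-dienoate (both C9 epimers) | CCOC(=O)/C=C(\C)CCC[C@](C)(CC(O)/C=C/C)C12OCC(C)(CO1)CO2 | intermediate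
11 | ethyl (2E,7R,10E)-3,7-dimethyl-7-(OBO)-9-oxododeca-2,10-dienoate | CCOC(=O)/C=C(\C)CCC[C@](C)(CC(=O)/C=C/C)C12OCC(C)(CO1)CO2 | intermediate
12 | ethyl (2E,7R,8Z,10E)-9-(tert-butyldimethylsilyloxy)-3,7-dimethyl-7-(OBO)dodeca-2,8,10-trienoate | CCOC(=O)/C=C(\C)CCC[C@](C)(/C=C(\O[Si](C)(C)C(C)(C)C)/C=C/C)C12OCC(C)(CO1)CO2 | intermediate
13 | (2E,7R,8Z,10E)-9-(tert-butyldimethylsilyloxy)-3,7-dimethyl-7-(OBO)dodeca-2,8,10-trien-1-ol | OC/C=C(\C)CCC[C@](C)(/C=C(\O[Si](C)(C)C(C)(C)C)/C=C/C)C12OCC(C)(CO1)CO2 | intermediate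
14 | (2E,7R,8Z,10E)-9-(tert-butyldimethylsilyloxy)-3,7-dimethyl-7-(OBO)dodeca-2,8,10-trienal | O=C/C=C(\C)CCC[C@](C)(/C=C(\O[Si](C)(C)C(C)(C)C)/C=C/C)C12OCC(C)(CO1)CO2 | intermediate
15 | trans-fused Δ6-octalin: C4 (β-CH3, α-OBO), 5α-H, C6 OTBS (C6=C7 enol ether), C8 (β-CH3, α-H), C9 (β-CHO, α-H), 10β-CH3 | O=C[C@@H]1[C@@]2(C)CCC[C@@](C)(C34OCC(C)(CO3)CO4)[C@@H]2C(O[Si](C)(C)C(C)(C)C)=C[C@@H]1C | intermediate
16 | as 15 with 9β-vinyl (C11=C12) in place of the formyl group | C=C[C@@H]1[C@@]2(C)CCC[C@@](C)(C34OCC(C)(CO3)CO4)[C@@H]2C(O[Si](C)(C)C(C)(C)C)=C[C@@H]1C | intermediate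
17 | 9β-vinyl-4α-OBO-4β,8,10β-trimethyl-Δ7-octalin-6-one (5α-H, 9α-H) | C=C[C@@H]1[C@@]2(C)CCC[C@@](C)(C34OCC(C)(CO3)CO4)[C@@H]2C(=O)C=C1C | intermediate
18 | 7α,8α-epoxide of 17 (8β-CH3) | C=C[C@@H]1[C@@]2(C)CCC[C@@](C)(C34OCC(C)(CO3)CO4)[C@@H]2C(=O)[C@H]5O[C@]51C | intermediate
19 | 8α-hydroxy-8β-methyl-6-ketone (9β-vinyl, 4α-OBO) | C=C[C@@H]1[C@@]2(C)CCC[C@@](C)(C34OCC(C)(CO3)CO4)[C@@H]2C(=O)C[C@@]1(C)O | intermediate
20 | 6α,8α-diol (9β-vinyl, 4α-OBO) | C=C[C@@H]1[C@@]2(C)CCC[C@@](C)(C34OCC(C)(CO3)CO4)[C@@H]2[C@@H](O)C[C@@]1(C)O | intermediate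
21 | 3-hydroxy-2-(hydroxymethyl)-2-methylpropyl 6α,8α-dihydroxy-9β-vinyl-decalin-4α-carboxylate | C=C[C@@H]1[C@@]2(C)CCC[C@@](C)(C(=O)OCC(C)(CO)CO)[C@@H]2[C@@H](O)C[C@@]1(C)O | intermediate
22 | methyl 6α,8α-dihydroxy-4β,8β,10β-trimethyl-9β-vinyl-decalin-4α-carboxylate (5α-H, 9α-H) | C=C[C@@H]1[C@@]2(C)CCC[C@@](C)(C(=O)OC)[C@@H]2[C@@H](O)C[C@@]1(C)O | intermediate
23 | methacrolein | C=C(C)C=O | starting material
24 | (3S)-2-methylhex-1-en-5-yn-3-ol | C=C(C)[C@@H](O)CC#C | intermediate
25 | (3S)-2-methylhept-1-en-5-yn-3-ol | C=C(C)[C@@H](O)CC#CC | intermediate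
26 | (3S,5E)-6-iodo-2-methylhepta-1,5-dien-3-ol | C=C(C)[C@@H](O)C/C=C(\C)I | intermediate
27 | (3S,5E)-6-iodo-2-methylhepta-1,5-dien-3-yl acrylate | C=C(C)[C@@H](OC(=O)C=C)C/C=C(\C)I | intermediate
28 | (5S)-5-[(2E)-3-iodobut-2-en-1-yl]-4-methylfuran-2(5H)-one | C/C(I)=C\C[C@@H]1OC(=O)C=C1C | intermediate
29 | B-alkyl-9-BBN adduct of 22 (boron on C12) | B1(CC[C@@H]3[C@@]4(C)CCC[C@@](C)(C(=O)OC)[C@@H]4[C@@H](O)C[C@@]3(C)O)C2CCCC1CCC2 | intermediate
30 | methyl 6α,8α-dihydroxy decalin-4α-carboxylate with the 9β side chain CH2CH2–C(CH3)=CH–CH2–[(5'S)-4'-methylbutenolide], 13E | C/C(CC[C@@H]1[C@@]2(C)CCC[C@@](C)(C(=O)OC)[C@@H]2[C@@H](O)C[C@@]1(C)O)=C\C[C@@H]1OC(=O)C=C1C | intermediate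
31 | CNP0324515.1: as 30 with C13=C16 methylene and (14S)-hydroperoxide | C=C(CC[C@@H]1[C@@]2(C)CCC[C@@](C)(C(=O)OC)[C@@H]2[C@@H](O)C[C@@]1(C)O)[C@H](C[C@@H]1OC(=O)C=C1C)OO | target

## Step count and risks

Total step count: 25. Longest linear sequence: 20 (steps 1–18, 24, 25); the butenolide branch is steps 19–23.

**Step 13 (key step).** What may go wrong: the congested cycloaddition may be slower than loss of the silyl dienol ether or oligomerisation of the enal, and endo control may erode at the temperature required. Fallback (dienophile at the ester oxidation level): setting out from 12, the enoate itself is heated (toluene, sealed tube, 170 °C, BHT) to the ester cycloadduct F1. Reduction with iBu2AlH gives the primary alcohol F2, and oxidation (Dess–Martin periodinane, pyridine) returns to the route at 15.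

**Step 25.** What may go wrong: singlet oxygen attacks both faces of the C13=C14 bond and can also abstract hydrogen from C15, so the wanted hydroperoxide forms without facial control and must be separated from its C14 epimer and the C13 regioisomers. Fallback (reagent-controlled, stereoconvergent): setting out from 30, the same photooxygenation is run and the secondary hydroperoxides, 31 and its C14 epimer F3, are reduced together (PPh3) to the allylic alcohols F4. Chemoselective allylic oxidation (MnO2) gives the single enone F5. Corey–Bakshi–Shibata reduction ((S)-Me-CBS oxazaborolidine, BH3·SMe2) should give the (14R)-alcohol F6. Mesylation (MsCl, Et3N, −30 °C; the hindered ring hydroxyls are expected not to react) gives the mesylate F7. Displacement with inversion by hydrogen peroxide (H2O2, KOH, MeOH, 0 °C) returns to the route at 31.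

**Step 24.** What may go wrong: slow hydroboration of the vinyl group flanked by two fully substituted carbons, and base-induced epimerisation at C5' or opening of the butenolide during transmetalation. Fallback (base-free cross-electrophile coupling): setting out from 22, hydroboration–oxidation (9-BBN; NaBO3) gives the primary alcohol F8 and iodination (I2, PPh3, imidazole) the primary iodide F9. Nickel-catalysed reductive coupling with 28 (NiI2, 4,4'-di-tert-butyl-2,2'-bipyridine, zinc, DMA) returns to the route at 30.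

## Further compounds

F1 | step 13 | ethyl ester analogue of 15 (9β-CO2Et cycloadduct) | CCOC(=O)[C@@H]1[C@@]2(C)CCC[C@@](C)(C34OCC(C)(CO3)CO4)[C@@H]2C(O[Si](C)(C)C(C)(C)C)=C[C@@H]1C
F2 | step 13 | 9β-hydroxymethyl analogue of 15 | OC[C@@H]1[C@@]2(C)CCC[C@@](C)(C34OCC(C)(CO3)CO4)[C@@H]2C(O[Si](C)(C)C(C)(C)C)=C[C@@H]1C
F3 | step 25 | (14R)-hydroperoxide, C14 epimer of 31 | C=C(CC[C@@H]1[C@@]2(C)CCC[C@@](C)(C(=O)OC)[C@@H]2[C@@H](O)C[C@@]1(C)O)[C@@H](C[C@@H]1OC(=O)C=C1C)OO
F4 | step 25 | 14-hydroxy-13(16)-ene (both C14 epimers) | C=C(CC[C@@H]1[C@@]2(C)CCC[C@@](C)(C(=O)OC)[C@@H]2[C@@H](O)C[C@@]1(C)O)C(O)C[C@@H]1OC(=O)C=C1C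
F5 | step 25 | 14-oxo-13(16)-ene (enone) | C=C(CC[C@@H]1[C@@]2(C)CCC[C@@](C)(C(=O)OC)[C@@H]2[C@@H](O)C[C@@]1(C)O)C(=O)C[C@@H]1OC(=O)C=C1C
F6 | step 25 | (14R)-14-hydroxy-13(16)-ene | C=C(CC[C@@H]1[C@@]2(C)CCC[C@@](C)(C(=O)OC)[C@@H]2[C@@H](O)C[C@@]1(C)O)[C@@H](C[C@@H]1OC(=O)C=C1C)O
F7 | step 25 | (14R)-14-methanesulfonate | C=C(CC[C@@H]1[C@@]2(C)CCC[C@@](C)(C(=O)OC)[C@@H]2[C@@H](O)C[C@@]1(C)O)[C@@H](C[C@@H]1OC(=O)C=C1C)OS(C)(=O)=O
F8 | step 24 | 12-hydroxy compound (9β-CH2CH2OH) from 22 | OCC[C@@H]1[C@@]2(C)CCC[C@@](C)(C(=O)OC)[C@@H]2[C@@H](O)C[C@@]1(C)O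
F9 | step 24 | 12-iodo compound (9β-CH2CH2I) | ICC[C@@H]1[C@@]2(C)CCC[C@@](C)(C(=O)OC)[C@@H]2[C@@H](O)C[C@@]1(C)O
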